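**Plan**
- Retrosynthesis: cut the O3–benzoyl ester, C5=C6 (Wittig), C11=C12 (cross-metathesis), C13–C14 (crotylboration) and C14–C15 (vinyl addition to a C15 ketone); the cyclopentane is then cut at C1–C2 and C3–C4 by a formal (3+2) cycloaddition.
- Enabling feature: ring atoms C4–C15–C1 with the C5 branch on C4 are a masked acetoacetate (C5 carboxyl, C15 ketone, C1 the γ-carbon), and C2(Me)–C3(O) is the enol ether of propanal. A rhodium enolcarbene from silylated methyl diazoacetoacetate is electrophilic at C1 and nucleophilic at C4; an (E)-propenyl silyl ether is the reverse at C2 and C3.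
- Forward order: cyclopentene (step 4), ester reduction, desilylation, a temporary acetonide ring across O3/O5, vinyl addition and acetylation at C15, C14 aldehyde, crotylation, cross-metathesis, acetonide removal, C5 enal, C3 benzoate.
- Stereochemistry: C2/C3 from the cycloaddition (chiral dirhodium catalyst, trans ring closure); C4 from the thermodynamically cis-fused acetonide; C15 from addition to the convex face of that bicycle; C14/C13 from Brown's (Z)-crotylborane; both alkenes E from metathesis and a stabilised ylide.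

Key step: step 4

Locants: target numbering is used throughout. Ring: C1 (CH2), C2 (CHMe), C3 (CH–O), C4 (CH), C15 (C–O). Enal: C5=C6(Me)–C7HO. Chain: C14 (CH–O), C13 (CHMe), C12=C11, C10 (CMe2), C9 (C=O), C8 (Me).

Assumption: the crotylborane from (−)-α-pinene in step 10 is written on the basis of the usual facial model; if the sense is opposite, the enantiomeric reagent is used with no other change. The enantiomer of the PTTL catalyst that gives (4R,5S)-6 is used in step 4.

**Route**

Step 1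
Reactants: 1 methyl acetoacetate
Product: 2 methyl 2-diazo-3-oxobutanoate
Conditions: p-ABSA, Et3N, MeCN, 0 °C to rt
Reagents that add atoms: 4-acetamidobenzenesulfonyl azide, CC(=O)Nc1ccc(cc1)S(=O)(=O)N=[N+]=[N-]
Why: Regitz diazo transfer to the doubly activated methylene of a β-keto ester.

Step 2
Reactants: 2 methyl 2-diazo-3-oxobutanoate
Product: 3 methyl 3-[(tert-butyldimethylsilyl)oxy]-2-diazobut-3-enoate
Conditions: TBSOTf, Et3N, CH2Cl2, 0 °C
Reagents that add atoms: tert-butyldimethylsilyl triflate, CC(C)(C)[Si](C)(C)OS(=O)(=O)C(F)(F)F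
Why: soft enolisation and O-silylation of the acetyl group gives the silyl enoldiazoacetate, the standard precursor of metal enolcarbenes.

Step 3
Reactants: 4 allyloxy(tert-butyl)dimethylsilane
Product: 5 (E)-tert-butyldimethyl(prop-1-en-1-yloxy)silane
Conditions: [Ir(cod)(PMePh2)2]PF6 (1 mol%, pre-activated with H2), THF, rt
Reagents that add atoms: none
Why: cationic iridium-hydride isomerisation of an allyl silyl ether to the propenyl ether, which should be (E)-selective with this catalyst.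

Step 4
Reactants: 3 methyl 3-[(tert-butyldimethylsilyl)oxy]-2-diazobut-3-enoate; 5 (E)-tert-butyldimethyl(prop-1-en-1-yloxy)silane
Product: 6 methyl (4R,5S)-2,5-bis[(tert-butyldimethylsilyl)oxy]-4-methylcyclopent-1-ene-1-carboxylate
Conditions: Rh2(PTTL)4 (1–2 mol%) of the appropriate hand, 5 (2 equiv), 4 Å MS, CH2Cl2, −20 °C to rt, slow addition of 3
Reagents that add atoms: none
Why: Rh2(PTTL)4 expels N2 from 3 to give a rhodium enolcarbene that is electrophilic at its unsubstituted vinylogous CH2 (C1); the methyl-bearing carbon of enol ether 5 (C2) adds there, and the vinyl–rhodium σ-bond at C4 then closes onto the silyloxocarbenium carbon C3 with release of the catalyst, a stepwise formal (3+2) cycloaddition that makes C1–C2 and C3–C4 in one operation. The closest known reaction type is the dirhodium-catalysed formal (3+2) cycloaddition of silyl enoldiazoacetates with enecarbamates and enol ethers (vinylogous reactivity of metal vinylcarbenes). The one ring is closed in the 5-exo-trig mode by an in-plane vinyl–metal nucleophile, so the restriction on enol-endo closures of π-enolates does not apply. C2 is set in the first bond formation, where the chiral carboxylate ligands select the enantioface of the (E)-enol ether, and C3 is set in the ring closure trans to the C2 methyl group, which keeps methyl and silyloxy apart on the forming ring. The step needs vinylogous attack in preference to attack at the carbene carbon, and the orientation methyl-carbon-to-CH2: the first is secured by the unsubstituted terminus and by the ester and silyloxy groups that screen the carbene carbon, the second by the polarity of the enol ether, whose β-carbon is its only nucleophilic site.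

Step 5
Reactants: 6 methyl (4R,5S)-2,5-bis[(tert-butyldimethylsilyl)oxy]-4-methylcyclopent-1-ene-1-carboxylate
Product: 7 [(4R,5S)-2,5-bis[(tert-butyldimethylsilyl)oxy]-4-methylcyclopent-1-en-1-yl]methanol
Conditions: iBu2AlH (2.5 equiv), CH2Cl2, −78 to −40 °C; aq. potassium sodium tartrate
Reagents that add atoms: none
Why: 1,2-reduction of the β-silyloxy acrylate to the allylic alcohol while the ketone stays masked as its silyl enol ether, which avoids a free β-keto ester with a β-leaving group.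

Step 6
Reactants: 7 [(4R,5S)-2,5-bis[(tert-butyldimethylsilyl)oxy]-4-methylcyclopent-1-en-1-yl]methanol
Product: 8 (2S,3S,4R)-3-hydroxy-2-(hydroxymethyl)-4-methylcyclopentan-1-one (C4 of the target is epimerisable here; the cis isomer is drawn)
Conditions: HF·pyridine, pyridine, THF, 0 °C to rt
Reagents that add atoms: none
Why: fluoride-driven cleavage of both silyl groups in a buffered medium should unveil the ketone by C-protonation of the enol without the acid-induced ionisation of the allylic alcohol.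

Step 7
Reactants: 8 (2S,3S,4R)-3-hydroxy-2-(hydroxymethyl)-4-methylcyclopentan-1-one
Product: 9 (4aS,7R,7aS)-2,2,7-trimethyltetrahydro-4H-cyclopenta[d][1,3]dioxin-5(4aH)-one
Conditions: Me2C(OMe)2, PPTS (cat.), acetone, rt
Reagents that add atoms: 2,2-dimethoxypropane, COC(C)(C)OC
Why: acetonide formation across O3 and O5 under equilibrating conditions; C4 can epimerise through the enol, and the cis-fused dioxane–cyclopentanone should be strongly favoured over the strained trans-fused one, which fixes C4 cis to the C3 oxygen.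

Step 8
Reactants: 9 (4aS,7R,7aS)-2,2,7-trimethyltetrahydro-4H-cyclopenta[d][1,3]dioxin-5(4aH)-one
Product: 11 (4aS,5S,7R,7aS)-5-ethenyl-2,2,7-trimethylhexahydrocyclopenta[d][1,3]dioxin-5-yl acetate, via bromomagnesium alkoxide 10 (not isolated)
Conditions: CH2=CHMgBr, LaCl3·2LiCl (0.3 equiv), THF, −78 to 0 °C; then Ac2O, DMAP (cat.), 0 °C to rt
Reagents that add atoms: vinylmagnesium bromide, C=C[Mg]Br; acetic anhydride, CC(=O)OC(C)=O
Why: lanthanide-assisted Grignard 1,2-addition to the convex face of the cis-fused bicycle (anti to the C4–C5 bond) should place the vinyl group trans and the oxygen cis to C5, setting C15, and the hindered tertiary alkoxide is acetylated in the flask, the dependable way to a tertiary acetate.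

Step 9
Reactants: 11 (4aS,5S,7R,7aS)-5-ethenyl-2,2,7-trimethylhexahydrocyclopenta[d][1,3]dioxin-5-yl acetate
Product: 13 (4aS,5R,7R,7aS)-5-formyl-2,2,7-trimethylhexahydrocyclopenta[d][1,3]dioxin-5-yl acetate, via ozonide 12 (not isolated)
Conditions: O3, CH2Cl2, −78 °C; then PPh3, −78 °C to rt
Reagents that add atoms: ozone, [O-][O+]=O
Why: ozonolysis with reductive work-up of the only alkene present; the acetonide has no acetal C–H and the product aldehyde has no α-hydrogen, so neither over-oxidation nor epimerisation is expected.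

Step 10
Reactants: 13 (4aS,5R,7R,7aS)-5-formyl-2,2,7-trimethylhexahydrocyclopenta[d][1,3]dioxin-5-yl acetate
Product: 15 (4aS,5R,7R,7aS)-5-[(1R,2S)-1-hydroxy-2-methylbut-3-en-1-yl]-2,2,7-trimethylhexahydrocyclopenta[d][1,3]dioxin-5-yl acetate, via borinate ester 14 (not isolated)
Conditions: cis-2-butene, KOtBu, n-BuLi, THF, −78 to −45 °C; (+)-Ipc2BOMe, −78 °C; BF3·OEt2; then 13, −78 °C; aq. H2O2, pH 7 buffer, MeOH, 0 °C to rt
Reagents that add atoms: (Z)-crotyldiisopinocampheylborane made in the flask from cis-2-butene and (+)-Ipc2BOMe [from (−)-α-pinene], C/C=C\CB([C@H]1C[C@H]2C[C@@H]([C@@H]1C)C2(C)C)[C@H]1C[C@H]2C[C@@H]([C@@H]1C)C2(C)C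
Why: Brown crotylboration through a chair Zimmerman–Traxler transition state; the (Z)-crotyl geometry gives the 13,14-syn pair and the isopinocampheyl groups from (−)-α-pinene should direct attack to the Re face of the aldehyde, giving (14R,13S) under reagent control.

Step 11
Reactants: 15 (4aS,5R,7R,7aS)-5-[(1R,2S)-1-hydroxy-2-methylbut-3-en-1-yl]-2,2,7-trimethylhexahydrocyclopenta[d][1,3]dioxin-5-yl acetate
Product: 16 (1R,2S)-1-[(4aS,5R,7R,7aS)-5-acetoxy-2,2,7-trimethylhexahydrocyclopenta[d][1,3]dioxin-5-yl]-2-methylbut-3-en-1-yl acetate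
Conditions: Ac2O, pyridine, DMAP (cat.), CH2Cl2, rt
Reagents that add atoms: acetic anhydride, CC(=O)OC(C)=O
Why: routine DMAP-catalysed acetylation of the secondary C14 alcohol.

Step 12
Reactants: 17 2,2-dimethylbut-3-enoic acid
Product: 18 3,3-dimethylpent-4-en-2-one
Conditions: MeLi (2.2 equiv), Et2O, 0 °C to rt; inverse quench into cold aq. HCl
Reagents that add atoms: methyllithium, [Li]C
Why: addition of methyllithium to the lithium carboxylate gives a stable gem-diolate that releases the methyl ketone on quench; the α-quaternary centre blocks over-addition and conjugation.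

Step 13
Reactants: 16 (1R,2S)-1-[(4aS,5R,7R,7aS)-5-acetoxy-2,2,7-trimethylhexahydrocyclopenta[d][1,3]dioxin-5-yl]-2-methylbut-3-en-1-yl acetate; 18 3,3-dimethylpent-4-en-2-one
Product: 19 (1R,2S,3E)-1-[(4aS,5R,7R,7aS)-5-acetoxy-2,2,7-trimethylhexahydrocyclopenta[d][1,3]dioxin-5-yl]-2,5,5-trimethyl-6-oxohept-3-en-1-yl acetate
Conditions: second-generation Hoveyda–Grubbs catalyst [RuCl2(H2IMes)(=CH-C6H4-2-OiPr)] (10 mol%), 18 (5 equiv), CH2Cl2, 40 °C
Reagents that add atoms: none
Why: olefin cross-metathesis between a terminal alkene and an excess of a vinyl group on a quaternary carbon, which does not homodimerise, should give the (E)-1,2-disubstituted alkene with loss of ethylene.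

Step 14
Reactants: 19 (1R,2S,3E)-1-[(4aS,5R,7R,7aS)-5-acetoxy-2,2,7-trimethylhexahydrocyclopenta[d][1,3]dioxin-5-yl]-2,5,5-trimethyl-6-oxohept-3-en-1-yl acetate
Product: 20 (1R,2S,3E)-1-[(1R,2S,3S,4R)-1-acetoxy-3-hydroxy-2-(hydroxymethyl)-4-methylcyclopentyl]-2,5,5-trimethyl-6-oxohept-3-en-1-yl acetate
Conditions: AcOH/H2O/THF (3:1:1), 40 °C
Reagents that add atoms: none
Why: mild acid hydrolysis of the 1,3-dioxane acetonide, which has done its work, under conditions that should leave the acetates, the ketone and the alkene untouched.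

Step 15
Reactants: 20 (1R,2S,3E)-1-[(1R,2S,3S,4R)-1-acetoxy-3-hydroxy-2-(hydroxymethyl)-4-methylcyclopentyl]-2,5,5-trimethyl-6-oxohept-3-en-1-yl acetate
Product: 22 (1R,2S,3E)-1-[(1R,2S,3S,4R)-1-acetoxy-3-hydroxy-4-methyl-2-[(E)-2-methyl-3-oxoprop-1-en-1-yl]cyclopentyl]-2,5,5-trimethyl-6-oxohept-3-en-1-yl acetate, via hydroxy aldehyde 21 (not isolated)
Conditions: TEMPO (0.2 equiv), PhI(OAc)2 (1.2 equiv), CH2Cl2, rt; then Ph3P=C(CH3)CHO (2 equiv), 40 °C
Reagents that add atoms: 2-(triphenylphosphoranylidene)propanal, CC(C=O)=P(c1ccccc1)(c1ccccc1)c1ccccc1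
Why: oxoammonium oxidation selective for the primary alcohol, then a Wittig reaction of the stabilised formyl ylide in the same flask, which should give the (E)-2-methyl enal and trap the epimerisable C5 aldehyde before it can equilibrate at C4.

Step 16
Reactants: 22 (1R,2S,3E)-1-[(1R,2S,3S,4R)-1-acetoxy-3-hydroxy-4-methyl-2-[(E)-2-methyl-3-oxoprop-1-en-1-yl]cyclopentyl]-2,5,5-trimethyl-6-oxohept-3-en-1-yl acetate
Product: 23 the target (2R,3S,4S,13S,14R,15R; 5E,11E), the C3 benzoate of 22
Conditions: BzCl, pyridine, DMAP (cat.), CH2Cl2, 0 °C to rt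
Reagents that add atoms: benzoyl chloride, O=C(Cl)c1ccccc1
Why: DMAP-catalysed benzoylation of the one remaining free hydroxyl group, under conditions too mild to deprotonate the γ-position of the enal.

**Compound list**

1 | methyl acetoacetate | COC(=O)CC(C)=O | starting material
2 | methyl 2-diazo-3-oxobutanoate | COC(=O)C(=[N+]=[N-])C(C)=O | intermediate
3 | methyl 3-[(tert-butyldimethylsilyl)oxy]-2-diazobut-3-enoate | COC(=O)C(=[N+]=[N-])C(=C)O[Si](C)(C)C(C)(C)C | intermediate
4 | allyloxy(tert-butyl)dimethylsilane | C=CCO[Si](C)(C)C(C)(C)C | starting material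
5 | (E)-tert-butyldimethyl(prop-1-en-1-yloxy)silane | C/C=C/O[Si](C)(C)C(C)(C)C | intermediate
6 | methyl (4R,5S)-2,5-bis[(tert-butyldimethylsilyl)oxy]-4-methylcyclopent-1-ene-1-carboxylate | COC(=O)C1=C(O[Si](C)(C)C(C)(C)C)C[C@@H](C)[C@@H]1O[Si](C)(C)C(C)(C)C | intermediate
7 | [(4R,5S)-2,5-bis[(tert-butyldimethylsilyl)oxy]-4-methylcyclopent-1-en-1-yl]methanol | OCC1=C(O[Si](C)(C)C(C)(C)C)C[C@@H](C)[C@@H]1O[Si](C)(C)C(C)(C)C | intermediate
8 | (2S,3S,4R)-3-hydroxy-2-(hydroxymethyl)-4-methylcyclopentan-1-one | O=C1C[C@@H](C)[C@H](O)[C@@H]1CO | intermediate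
9 | (4aS,7R,7aS)-2,2,7-trimethyltetrahydro-4H-cyclopenta[d][1,3]dioxin-5(4aH)-one (cis-fused acetonide ketone) | O=C1C[C@@H](C)[C@H](OC2(C)C)[C@@H]1CO2 | intermediate
10 | bromomagnesium (4aS,5S,7R,7aS)-5-ethenyl-2,2,7-trimethylhexahydrocyclopenta[d][1,3]dioxin-5-olate | C=C[C@@]1(O[Mg]Br)C[C@@H](C)[C@H](OC2(C)C)[C@@H]1CO2 | intermediate (not isolated)
11 | (4aS,5S,7R,7aS)-5-ethenyl-2,2,7-trimethylhexahydrocyclopenta[d][1,3]dioxin-5-yl acetate | C=C[C@@]1(OC(C)=O)C[C@@H](C)[C@H](OC2(C)C)[C@@H]1CO2 | intermediate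
12 | (4aS,5R,7R,7aS)-2,2,7-trimethyl-5-(1,2,4-trioxolan-3-yl)hexahydrocyclopenta[d][1,3]dioxin-5-yl acetate (ozonide, epimers at the trioxolane carbon) | C1OC(OO1)[C@@]2(OC(C)=O)C[C@@H](C)[C@H](OC3(C)C)[C@@H]2CO3 | intermediate (not isolated)
13 | (4aS,5R,7R,7aS)-5-formyl-2,2,7-trimethylhexahydrocyclopenta[d][1,3]dioxin-5-yl acetate | O=C[C@@]1(OC(C)=O)C[C@@H](C)[C@H](OC2(C)C)[C@@H]1CO2 | intermediate
14 | diisopinocampheylborinate ester of 15 | B([C@H]1C[C@H]2C[C@@H]([C@@H]1C)C2(C)C)([C@H]1C[C@H]2C[C@@H]([C@@H]1C)C2(C)C)O[C@H]([C@@H](C)C=C)[C@@]1(OC(C)=O)C[C@@H](C)[C@H](OC2(C)C)[C@@H]1CO2 | intermediate (not isolated)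
15 | (4aS,5R,7R,7aS)-5-[(1R,2S)-1-hydroxy-2-methylbut-3-en-1-yl]-2,2,7-trimethylhexahydrocyclopenta[d][1,3]dioxin-5-yl acetate | O[C@H]([C@@H](C)C=C)[C@@]1(OC(C)=O)C[C@@H](C)[C@H](OC2(C)C)[C@@H]1CO2 | intermediate
16 | (1R,2S)-1-[(4aS,5R,7R,7aS)-5-acetoxy-2,2,7-trimethylhexahydrocyclopenta[d][1,3]dioxin-5-yl]-2-methylbut-3-en-1-yl acetate | CC(=O)O[C@H]([C@@H](C)C=C)[C@@]1(OC(C)=O)C[C@@H](C)[C@H](OC2(C)C)[C@@H]1CO2 | intermediate
17 | 2,2-dimethylbut-3-enoic acid | C=CC(C)(C)C(=O)O | starting material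
18 | 3,3-dimethylpent-4-en-2-one | C=CC(C)(C)C(C)=O | intermediate
19 | (1R,2S,3E)-1-[(4aS,5R,7R,7aS)-5-acetoxy-2,2,7-trimethylhexahydrocyclopenta[d][1,3]dioxin-5-yl]-2,5,5-trimethyl-6-oxohept-3-en-1-yl acetate | CC(=O)O[C@H]([C@@H](C)/C=C/C(C)(C)C(C)=O)[C@@]1(OC(C)=O)C[C@@H](C)[C@H](OC2(C)C)[C@@H]1CO2 | intermediate
20 | (1R,2S,3E)-1-[(1R,2S,3S,4R)-1-acetoxy-3-hydroxy-2-(hydroxymethyl)-4-methylcyclopentyl]-2,5,5-trimethyl-6-oxohept-3-en-1-yl acetate | CC(=O)O[C@H]([C@@H](C)/C=C/C(C)(C)C(C)=O)[C@@]1(OC(C)=O)C[C@@H](C)[C@H](O)[C@@H]1CO | intermediate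
21 | (1R,2S,3E)-1-[(1R,2S,3S,4R)-1-acetoxy-2-formyl-3-hydroxy-4-methylcyclopentyl]-2,5,5-trimethyl-6-oxohept-3-en-1-yl acetate | CC(=O)O[C@H]([C@@H](C)/C=C/C(C)(C)C(C)=O)[C@@]1(OC(C)=O)C[C@@H](C)[C@H](O)[C@@H]1C=O | intermediate (not isolated)
22 | (1R,2S,3E)-1-[(1R,2S,3S,4R)-1-acetoxy-3-hydroxy-4-methyl-2-[(E)-2-methyl-3-oxoprop-1-en-1-yl]cyclopentyl]-2,5,5-trimethyl-6-oxohept-3-en-1-yl acetate | CC(=O)O[C@H]([C@@H](C)/C=C/C(C)(C)C(C)=O)[C@@]1(OC(C)=O)C[C@@H](C)[C@H](O)[C@@H]1/C=C(\C)C=O | intermediate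
23 | target: 3-O-benzoyl-14,15-di-O-acetyl seco-diterpenoid (2R,3S,4S,13S,14R,15R; 5E,11E) | CC(=O)O[C@H]([C@@H](C)/C=C/C(C)(C)C(C)=O)[C@@]1(OC(C)=O)C[C@@H](C)[C@H](OC(=O)c2ccccc2)[C@@H]1/C=C(\C)C=O | target

**Count**

Total steps: 16. Longest linear sequence: 14 steps (steps 1, 2, 4–11, 13–16).

**Steps most likely to fail**

1. Step 4. The enol ether attacks a carbon remote from the chiral ligands, so enantiofacial discrimination may be weak. Attack at the carbene carbon (cyclopropanation), or allylic C–H functionalisation with Cope rearrangement, may compete with vinylogous attack. The silyloxocarbenium ion may also lose silicon before ring closure, giving an open-chain aldehyde. Fallback: relay the absolute configuration from a covalently bound, non-silyl auxiliary on the enol ether oxygen and use an achiral catalyst. It sets out from diazo ester 3 and returns at dihydroxy ketone 8. Commercial (S)-1-(2,4,6-triisopropylphenyl)ethanol is O-allylated (KH, allyl bromide, THF) to the allyl ether F1 and isomerised with the iridium catalyst of step 3 to the (E)-prop-1-enyl ether F2. Annulation of 3 with F2 under Rh2(OPiv)4 should give methyl (4R,5S)-2-[(tert-butyldimethylsilyl)oxy]-4-methyl-5-[(S)-1-(2,4,6-triisopropylphenyl)ethoxy]cyclopent-1-ene-1-carboxylate F3, the aryl group screening one face of the enol ether. iBu2AlH reduction gives the allylic alcohol F4, HF·pyridine unveils the hydroxymethyl ketone F5, and TFA in CH2Cl2 at 0 °C cleaves the benzylic ether to give 8. The auxiliary antipode is taken if the facial sense is opposite.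

2. Step 13. Productive metathesis between a branched terminal alkene and an alkene on a quaternary carbon may be slow, so that catalyst decomposition and homodimerisation of 16 take over. Fallback: make C11=C12 by Julia–Kocienski olefination in place of metathesis. It sets out from diacetate 16 and returns at 19. Ozonolysis of 16 with NaBH4 work-up gives the C12 primary alcohol F6. Mitsunobu reaction with 1-phenyl-1H-tetrazole-5-thiol (PPh3, DIAD) gives the sulfide F7, and oxidation with (NH4)6Mo7O24/H2O2 gives the sulfone F8. Deprotonation of F8 with KN(SiMe3)2 in DME at −60 °C in the presence of 2,2-dimethyl-3-oxobutanal should give the (E)-alkene 19.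

3. Step 10. The α-quaternary aldehyde is slow to react, and its own Felkin preference opposes the reagent (mismatched double diastereodifferentiation), so facial selectivity at C14 may be poor. Fallback: an auxiliary-controlled Evans syn-aldol in place of the crotylboration. It sets out from aldehyde 13 and returns at diacetate 16. The dibutylboron enolate of (R)-4-benzyl-3-propionyloxazolidin-2-one (Bu2BOTf, iPr2NEt, CH2Cl2, −78 to 0 °C) adds to 13 to give the (2R,3R) syn-aldol imide F9. Acetylation (Ac2O, pyridine, DMAP) gives the diacetate imide F10, and EtSLi in THF at 0 °C exchanges the auxiliary for the S-ethyl thioester F11. Fukuyama reduction (Et3SiH, Pd/C, acetone) gives the C12 aldehyde F12, and non-basic methylenation (Zn, CH2I2, TiCl4, THF) gives 16.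

**Further compounds**

F1 | step 4 | (S)-2-[1-(allyloxy)ethyl]-1,3,5-triisopropylbenzene | C[C@H](OCC=C)c1c(C(C)C)cc(C(C)C)cc1C(C)C
F2 | step 4 | (S)-1,3,5-triisopropyl-2-[1-[(E)-prop-1-en-1-yloxy]ethyl]benzene | C[C@H](O/C=C/C)c1c(C(C)C)cc(C(C)C)cc1C(C)C
F3 | step 4 | methyl (4R,5S)-2-[(tert-butyldimethylsilyl)oxy]-4-methyl-5-[(S)-1-(2,4,6-triisopropylphenyl)ethoxy]cyclopent-1-ene-1-carboxylate | COC(=O)C1=C(O[Si](C)(C)C(C)(C)C)C[C@@H](C)[C@@H]1O[C@@H](C)c2c(C(C)C)cc(C(C)C)cc2C(C)C
F4 | step 4 | [(4R,5S)-2-[(tert-butyldimethylsilyl)oxy]-4-methyl-5-[(S)-1-(2,4,6-triisopropylphenyl)ethoxy]cyclopent-1-en-1-yl]methanol | OCC1=C(O[Si](C)(C)C(C)(C)C)C[C@@H](C)[C@@H]1O[C@@H](C)c2c(C(C)C)cc(C(C)C)cc2C(C)C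
F5 | step 4 | (2S,3S,4R)-2-(hydroxymethyl)-4-methyl-3-[(S)-1-(2,4,6-triisopropylphenyl)ethoxy]cyclopentan-1-one | O=C1C[C@@H](C)[C@H](O[C@@H](C)c2c(C(C)C)cc(C(C)C)cc2C(C)C)[C@@H]1CO
F6 | step 13 | (1R,2S)-1-[(4aS,5R,7R,7aS)-5-acetoxy-2,2,7-trimethylhexahydrocyclopenta[d][1,3]dioxin-5-yl]-3-hydroxy-2-methylpropyl acetate | CC(=O)O[C@H]([C@@H](C)CO)[C@@]1(OC(C)=O)C[C@@H](C)[C@H](OC2(C)C)[C@@H]1CO2
F7 | step 13 | C12 (1-phenyl-1H-tetrazol-5-yl) sulfide from F6, configuration unchanged | CC(=O)O[C@H]([C@@H](C)CSc3nnnn3c4ccccc4)[C@@]1(OC(C)=O)C[C@@H](C)[C@H](OC2(C)C)[C@@H]1CO2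
F8 | step 13 | C12 (1-phenyl-1H-tetrazol-5-yl) sulfone from F7, configuration unchanged | CC(=O)O[C@H]([C@@H](C)CS(=O)(=O)c3nnnn3c4ccccc4)[C@@]1(OC(C)=O)C[C@@H](C)[C@H](OC2(C)C)[C@@H]1CO2
F9 | step 10 | (R)-3-[(2R,3R)-3-[(4aS,5R,7R,7aS)-5-acetoxy-2,2,7-trimethylhexahydrocyclopenta[d][1,3]dioxin-5-yl]-3-hydroxy-2-methylpropanoyl]-4-benzyloxazolidin-2-one | O[C@H]([C@@H](C)C(=O)N2[C@H](Cc3ccccc3)COC2=O)[C@@]1(OC(C)=O)C[C@@H](C)[C@H](OC4(C)C)[C@@H]1CO4
F10 | step 10 | C14 acetate of F9 | CC(=O)O[C@H]([C@@H](C)C(=O)N2[C@H](Cc3ccccc3)COC2=O)[C@@]1(OC(C)=O)C[C@@H](C)[C@H](OC4(C)C)[C@@H]1CO4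
F11 | step 10 | S-ethyl (2R,3R)-3-acetoxy-3-[(4aS,5R,7R,7aS)-5-acetoxy-2,2,7-trimethylhexahydrocyclopenta[d][1,3]dioxin-5-yl]-2-methylpropanethioate | CC(=O)O[C@H]([C@@H](C)C(=O)SCC)[C@@]1(OC(C)=O)C[C@@H](C)[C@H](OC2(C)C)[C@@H]1CO2
F12 | step 10 | (1R,2R)-1-[(4aS,5R,7R,7aS)-5-acetoxy-2,2,7-trimethylhexahydrocyclopenta[d][1,3]dioxin-5-yl]-2-methyl-3-oxopropyl acetate | CC(=O)O[C@H]([C@@H](C)C=O)[C@@]1(OC(C)=O)C[C@@H](C)[C@H](OC2(C)C)[C@@H]1CO2
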